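C4 carries three one-carbon arms, C3, C5 and C8, which is a trimethylenemethane skeleton. Arms C3 and C5 span the C2–O1 bond, the former C=O of vanillin. (Numbering: ring O1, aryl-bearing C2, spiro C3, benzyl-bearing C4, C5H2; epoxide C6H2 and O7; benzylic C8H2.)
The oxirane is the second ring and is formed last: epoxide ⇒ C3=C6 alkene ⇒ C3 ketone.
The C8–aryl bond comes from an isovanillyl cuprate and the C3-oxo/C4=C8 enone, which comes from allylic oxidation at C3 of the 4-methylene tetrahydrofuran.
The tetrahydrofuran is the first ring: palladium trimethylenemethane (3+2) cycloaddition of 2-[(trimethylsilyl)methyl]allyl acetate to O-silyl vanillin forms C2–C3 and O1–C5.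
C2 is set by the chiral ligand. C4 (protonation) and C3 (epoxidation) are relayed from C2: aryl and benzyl end cis, and O7 lies anti to both.

Key step: step 3

Assumption: the ligand antipode that gives (R)-6 is identified in a test run. Both antipodes are accessible from (R)- or (S)-BINOL.
Abbreviation: TBS = tert-butyldimethylsilyl.

Step 1
Reactants: 1 vanillin
Product: 2 4-(tert-butyldimethylsilyloxy)-3-methoxybenzaldehyde (O-TBS vanillin)
Conditions: TBSCl (1.1 equiv), imidazole (2 equiv), CH2Cl2, 0 °C to rt
Reagents that add atoms: tert-butyldimethylsilyl chloride (TBSCl), CC(C)(C)[Si](C)(C)Cl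
Why: Imidazole-promoted O-silylation of a phenol is routine, leaves the aldehyde untouched and creates no stereocentre.

Step 2
Reactants: 3 5-bromo-2-methoxyphenol
Product: 4 (5-bromo-2-methoxyphenoxy)(tert-butyl)dimethylsilane
Conditions: TBSCl (1.1 equiv), imidazole (2 equiv), CH2Cl2, 0 °C to rt
Reagents that add atoms: tert-butyldimethylsilyl chloride (TBSCl), CC(C)(C)[Si](C)(C)Cl
Why: The same O-silylation masks the acidic phenol so that the bromide can later be metalated, and silicon sits meta to bromine, so no silyl migration to the metalated carbon is possible.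

Step 3
Reactants: 2 O-TBS vanillin; 5 2-[(trimethylsilyl)methyl]allyl acetate (1.6 equiv)
Product: 6 (R)-2-[4-(TBS-oxy)-3-methoxyphenyl]-4-methylenetetrahydrofuran
Conditions: Pd(dba)2 (5 mol %), BINOL-derived phosphoramidite bearing a trans-2,5-diarylpyrrolidine (10 mol %), In(acac)3 (10 mol %), toluene, 25–50 °C
Reagents that add atoms: none
Why: Zerovalent palladium ionises the allylic acetate of 5 and the released acetate removes the silyl group, giving the zwitterionic palladium trimethylenemethane complex; its carbanionic arm adds to the carbonyl carbon of 2 activated by In(acac)3 (C2–C3), and the resulting indium alkoxide attacks the far terminus of the cationic π-allylpalladium unit (O1–C5). The closest known reaction type is the enantioselective palladium trimethylenemethane cycloaddition to aryl aldehydes with phosphoramidite ligands and a Lewis acid co-catalyst, of which this is a direct application. The single ring closes by intramolecular O-allylation, formally 5-exo-tet at C5 with palladium as the leaving group, and leaves C4=C8 exocyclic. The single new stereocentre C2 is fixed in the C–C bond-forming event, where the ligand pocket exposes the Re face of the aldehyde and so gives the R configuration. The step needs enantioface selection, which the ligand supplies, and ring closure ahead of O-silylation of the alkoxide by trimethylsilyl acetate, which the indium co-catalyst secures while also offsetting the low electrophilicity of the electron-rich aldehyde; regiochemistry is no issue because the unsubstituted donor is symmetric, and the aryl silyl ether is inert to acetate.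

Step 4
Reactants: 6 (R)-2-aryl-4-methylenetetrahydrofuran
Product: 7 (2S,3R)-2-[4-(TBS-oxy)-3-methoxyphenyl]-4-methylenetetrahydrofuran-3-ol (hydroxyl expected trans to the aryl group; any C3 epimer is carried along, since both converge in step 5)
Conditions: SeO2 (0.4 equiv), t-BuOOH (2.5 equiv, decane), CH2Cl2, 0 °C to rt, stopped short of full conversion
Reagents that add atoms: selenium dioxide, O=[Se]=O (transfers the oxygen); tert-butyl hydroperoxide, CC(C)(C)OO (terminal oxygen source)
Why: In this Riley allylic hydroxylation, an ene reaction at C8 followed by a 2,3-sigmatropic shift restores the exocyclic alkene and should place oxygen on C3 anti to the aryl group, because the C5–H bonds are inductively deactivated by O1, in the way methallyl ethers are hydroxylated at the carbon remote from oxygen.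

Step 5
Reactants: 7 allylic alcohol
Product: 8 (S)-2-[4-(TBS-oxy)-3-methoxyphenyl]-4-methylenedihydrofuran-3(2H)-one
Conditions: Dess–Martin periodinane (1.3 equiv), solid NaHCO3 (5 equiv), CH2Cl2, 0 °C; cold filtration through a short silica plug, solution used at once
Reagents that add atoms: none
Why: Buffered Dess–Martin oxidation is fast, close to neutral and free of amines or metals, so the acidic C2–H and the exocyclic position of the double bond should be kept as long as the α-methylene ketone is not stored.

Step 6
Reactants: 8 exocyclic enone; 4 silylated aryl bromide (2.6 equiv)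
Product: 12 (2S,4S)-2-[4-(TBS-oxy)-3-methoxyphenyl]-4-[3-(TBS-oxy)-4-methoxybenzyl]dihydrofuran-3(2H)-one, via aryllithium 9 (not isolated), via lithium diarylcuprate 10 (not isolated), via lithium enolate 11 (not isolated)
Conditions: 4, t-BuLi (5.2 equiv), Et2O, −78 °C; CuBr·SMe2 (1.3 equiv), −78 to −40 °C; 8 in Et2O added slowly, −78 °C; precooled AcOH in THF, −78 °C
Reagents that add atoms: none
Why: Gilman cuprate 1,4-addition to an unhindered α-methylene ketone, the established way to attach side chains to methylenecyclopentanones, forms C8–aryl, and irreversible low-temperature protonation of the planar enolate 11 from the face opposite the C2 aryl group should leave the benzyl group cis to it (4S), as in kinetic protonation of α,γ-disubstituted butyrolactone enolates, while acetate is too weak a base to disturb C2.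

Step 7
Reactants: 12 ketone
Product: 13 (2R,4R)-2-[4-(TBS-oxy)-3-methoxyphenyl]-4-[3-(TBS-oxy)-4-methoxybenzyl]-3-methylenetetrahydrofuran (descriptors change by priority only; geometry unchanged)
Conditions: Zn, CH2Br2, TiCl4 premixed in THF (−40 to 5 °C, aged), then 12 in CH2Cl2, 0 °C to rt; aqueous work-up
Reagents that add atoms: dibromomethane, BrCBr
Why: Takai–Lombardo methylenation uses a non-basic gem-dimetallic reagent known to olefinate enolisable, α-stereogenic ketones without epimerisation, so C2 and C4 should be retained and the aryl silyl ethers tolerated.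

Step 8
Reactants: 13 exocyclic alkene
Product: 14 (3S,4S,7S)-4-[4-(TBS-oxy)-3-methoxyphenyl]-7-[3-(TBS-oxy)-4-methoxybenzyl]-1,5-dioxaspiro[2.4]heptane
Conditions: dimethyldioxirane (1.2 equiv, acetone), CH2Cl2, −20 to 0 °C
Reagents that add atoms: dimethyldioxirane, CC1(C)OO1
Why: In this concerted dioxirane epoxidation of a 1,1-disubstituted alkene the C2 aryl and C4 benzyl groups both cover one face, so oxygen should arrive on the open face and place O7 anti to both (spiro centre S), and the neutral medium spares the acid-sensitive spiro-epoxide.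

Step 9
Reactants: 14 bis-silyl ether
Product: 15 target, 4-[(3S,4S,7S)-7-(3-hydroxy-4-methoxybenzyl)-1,5-dioxaspiro[2.4]heptan-4-yl]-2-methoxyphenol
Conditions: Bu4NF (2.4 equiv), AcOH (2.4 equiv), THF, 0 °C
Reagents that add atoms: none
Why: Fluoride cleavage of aryl silyl ethers is rapid, and the acetic acid buffer keeps the phenols protonated, so neither quinone-methide opening at C2 nor phenoxide attack on the epoxide should occur and no stereocentre is touched.

Compound list
1 | vanillin | COc1cc(C=O)ccc1O | starting material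
2 | 4-(tert-butyldimethylsilyloxy)-3-methoxybenzaldehyde | COc1cc(C=O)ccc1O[Si](C)(C)C(C)(C)C | intermediate
3 | 5-bromo-2-methoxyphenol | COc1ccc(Br)cc1O | starting material
4 | (5-bromo-2-methoxyphenoxy)(tert-butyl)dimethylsilane | COc1ccc(Br)cc1O[Si](C)(C)C(C)(C)C | intermediate
5 | 2-[(trimethylsilyl)methyl]allyl acetate | C[Si](C)(C)CC(=C)COC(C)=O | starting material
6 | (R)-2-[4-(TBS-oxy)-3-methoxyphenyl]-4-methylenetetrahydrofuran | C=C1CO[C@@H](c2ccc(O[Si](C)(C)C(C)(C)C)c(OC)c2)C1 | intermediate
7 | (2S,3R)-2-[4-(TBS-oxy)-3-methoxyphenyl]-4-methylenetetrahydrofuran-3-ol | C=C1CO[C@@H](c2ccc(O[Si](C)(C)C(C)(C)C)c(OC)c2)[C@@H]1O | intermediate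
8 | (S)-2-[4-(TBS-oxy)-3-methoxyphenyl]-4-methylenedihydrofuran-3(2H)-one | C=C1CO[C@@H](c2ccc(O[Si](C)(C)C(C)(C)C)c(OC)c2)C1=O | intermediate
9 | [3-(TBS-oxy)-4-methoxyphenyl]lithium | [Li]c1ccc(OC)c(O[Si](C)(C)C(C)(C)C)c1 | intermediate
10 | lithium bis[3-(TBS-oxy)-4-methoxyphenyl]cuprate | [Li+].COc1ccc([Cu-]c2ccc(OC)c(O[Si](C)(C)C(C)(C)C)c2)cc1O[Si](C)(C)C(C)(C)C | intermediate
11 | lithium (S)-2-aryl-4-benzyl-2,5-dihydrofuran-3-olate (C3=C4 enolate) | COc1ccc(CC2=C(O[Li])[C@H](c3ccc(O[Si](C)(C)C(C)(C)C)c(OC)c3)OC2)cc1O[Si](C)(C)C(C)(C)C | intermediate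
12 | (2S,4S)-2-[4-(TBS-oxy)-3-methoxyphenyl]-4-[3-(TBS-oxy)-4-methoxybenzyl]dihydrofuran-3(2H)-one (2,4-cis) | COc1ccc(C[C@H]2CO[C@@H](c3ccc(O[Si](C)(C)C(C)(C)C)c(OC)c3)C2=O)cc1O[Si](C)(C)C(C)(C)C | intermediate
13 | (2R,4R)-2-[4-(TBS-oxy)-3-methoxyphenyl]-4-[3-(TBS-oxy)-4-methoxybenzyl]-3-methylenetetrahydrofuran (2,4-cis) | COc1ccc(C[C@H]2CO[C@@H](c3ccc(O[Si](C)(C)C(C)(C)C)c(OC)c3)C2=C)cc1O[Si](C)(C)C(C)(C)C | intermediate
14 | (3S,4S,7S)-4-[4-(TBS-oxy)-3-methoxyphenyl]-7-[3-(TBS-oxy)-4-methoxybenzyl]-1,5-dioxaspiro[2.4]heptane | COc1ccc(C[C@H]2CO[C@@H](c3ccc(O[Si](C)(C)C(C)(C)C)c(OC)c3)[C@@]23CO3)cc1O[Si](C)(C)C(C)(C)C | intermediate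
15 | 4-[(3S,4S,7S)-7-(3-hydroxy-4-methoxybenzyl)-1,5-dioxaspiro[2.4]heptan-4-yl]-2-methoxyphenol (CNP0184956.1) | COc1ccc(C[C@H]2CO[C@@H](c3ccc(O)c(OC)c3)[C@@]23CO3)cc1O | target

Total step count: 9. Longest linear sequence: 8 (vanillin through steps 1 and 3–9).

Steps most likely to fail

Step 6. The enone may dimerise or oligomerise through its own enolate, or its double bond may migrate into the ring, before the cuprate captures it. Proton exchange may scramble C2, and the facial bias in the protonation at C4 may be weak. The fallback sets out from 7 and comes back at 12 without any enone or enolate.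
- Steglich esterification of 7 with picolinic acid (DCC, DMAP, CH2Cl2) should give the allylic picolinate F1.
- The arylmagnesium bromide F2 (from 4 and Mg in THF), combined with CuBr·SMe2, should displace the picolinate in the SN2′ sense at the unhindered C8. This gives the (R)-2-aryl-4-benzyl-2,5-dihydrofuran F3.
- BH3·THF at 0 °C should add to the trisubstituted C3=C4 bond from the face opposite the neighbouring C2 aryl group, with boron on C3 and hydrogen on C4, to give the alkylborane F4. This mirrors the hydroboration of 1-aryl glycals.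
- NaBO3·4H2O should convert F4 into the (2S,3R,4S)-alcohol F5, in which syn addition has already placed the benzyl group cis to the aryl group.
- Dess–Martin oxidation of F5 gives 12.

Step 4. Hydrogen abstraction may occur at C5 beside the ring oxygen instead of at C3. The ene reaction may also be sluggish, or over-oxidation may set in. The fallback sets out from 6 and comes back at 7, and it replaces the C–H oxidation by a kinetic enolisation that decides the regiochemistry.
- Lemieux–Johnson cleavage (OsO4 cat., NaIO4, 2,6-lutidine, dioxane–water) should give the (R)-5-aryldihydrofuran-3(2H)-one F6.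
- LiN(SiMe3)2 with Et3SiCl at −78 °C should deprotonate away from the alkoxy-bearing C5 and give the triethylsilyl enol ether F7.
- Rubottom oxidation (mCPBA, NaHCO3, CH2Cl2, 0 °C) should give the α-triethylsilyloxy ketone F8.
- Zn/CH2Br2/TiCl4 should put C8 back, giving the allylic silyl ether F9.
- AcOH–THF–water should free 7 while the aryl TBS ether stays in place.

Step 3. Addition to the electron-rich carbonyl may be slow, silyl transfer may capture the alkoxide before ring closure, or the enantioface discrimination may be insufficient. The fallback sets out from 2 and comes back at 6, and it makes the same two bonds in two separate operations.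
- [2-(Chloromethyl)allyl]tributylstannane F10 is prepared from 3-chloro-2-(chloromethyl)prop-1-ene and Bu3SnLi.
- F10 is added to 2 in a Keck allylation ((R)-BINOL, Ti(OiPr)4, 4 Å sieves, CH2Cl2, −20 °C). This should form C2–C3 and give the (R)-chlorohydrin F11.
- NaH in THF should then close O1–C5 by Williamson etherification (5-exo-tet) to give 6.

Further compounds
F1 | step 6 | (2S,3R)-2-[4-(TBS-oxy)-3-methoxyphenyl]-4-methylenetetrahydrofuran-3-yl picolinate | C=C1CO[C@@H](c2ccc(O[Si](C)(C)C(C)(C)C)c(OC)c2)[C@@H]1OC(=O)c1ccccn1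
F2 | step 6 | [3-(TBS-oxy)-4-methoxyphenyl]magnesium bromide | COc1ccc([Mg]Br)cc1O[Si](C)(C)C(C)(C)C
F3 | step 6 | (R)-2-[4-(TBS-oxy)-3-methoxyphenyl]-4-[3-(TBS-oxy)-4-methoxybenzyl]-2,5-dihydrofuran | COc1ccc(CC2=C[C@H](c3ccc(O[Si](C)(C)C(C)(C)C)c(OC)c3)OC2)cc1O[Si](C)(C)C(C)(C)C
F4 | step 6 | C3-borane of F3 (drawn as the monoalkylborane; boron trans to aryl and to benzyl) | COc1ccc(C[C@H]2CO[C@@H](c3ccc(O[Si](C)(C)C(C)(C)C)c(OC)c3)[C@@H]2B)cc1O[Si](C)(C)C(C)(C)C
F5 | step 6 | (2S,3R,4S)-2-[4-(TBS-oxy)-3-methoxyphenyl]-4-[3-(TBS-oxy)-4-methoxybenzyl]tetrahydrofuran-3-ol | COc1ccc(C[C@H]2CO[C@@H](c3ccc(O[Si](C)(C)C(C)(C)C)c(OC)c3)[C@@H]2O)cc1O[Si](C)(C)C(C)(C)C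
F6 | step 4 | (R)-5-[4-(TBS-oxy)-3-methoxyphenyl]dihydrofuran-3(2H)-one | O=C1CO[C@@H](c2ccc(O[Si](C)(C)C(C)(C)C)c(OC)c2)C1
F7 | step 4 | (R)-2-[4-(TBS-oxy)-3-methoxyphenyl]-4-(triethylsilyloxy)-2,5-dihydrofuran | CC[Si](CC)(CC)OC1=C[C@H](c2ccc(O[Si](C)(C)C(C)(C)C)c(OC)c2)OC1
F8 | step 4 | (4S,5S)-5-[4-(TBS-oxy)-3-methoxyphenyl]-4-(triethylsilyloxy)dihydrofuran-3(2H)-one (trans) | O=C1CO[C@@H](c2ccc(O[Si](C)(C)C(C)(C)C)c(OC)c2)[C@@H]1O[Si](CC)(CC)CC
F9 | step 4 | triethylsilyl ether of 7 | C=C1CO[C@@H](c2ccc(O[Si](C)(C)C(C)(C)C)c(OC)c2)[C@@H]1O[Si](CC)(CC)CC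
F10 | step 3 | [2-(chloromethyl)allyl]tributylstannane | CCCC[Sn](CCCC)(CCCC)CC(=C)CCl
F11 | step 3 | (R)-1-[4-(TBS-oxy)-3-methoxyphenyl]-3-(chloromethyl)but-3-en-1-ol | C=C(CCl)C[C@@H](O)c1ccc(O[Si](C)(C)C(C)(C)C)c(OC)c1
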